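The route rests on cutting the C2–C3 bond of ring C. In the target, C2 is a lone OCH2 carbon held between O1 of ring A and the stereocentre C3, which itself sits between the C4 carbonyl and ring B; C2 can therefore start life as a methyl ether on ring A. A chiral dirhodium carboxylate converts an α-diazo deoxybenzoin into a carbene at C3 that inserts into a methoxy C–H bond, closing ring C, forging C2–C3 and fixing (3S) in a single operation. The precursor carries a 2,6-dimethoxy-4-silyloxy ring A, so that either rotamer is productive, and a fully silylated ring B with its hydrated geranyl chain.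

Key step: step 12

Remark on the chemistry: atom labels (O1, C2, C3, C4, C5) and ring letters follow isoflavanone numbering; C3 is (S) and the side-chain alkene is (E) in every compound that contains them.

Assumption: the route is written for whichever enantiomer of Rh2(PTTL)4, dirhodium tetrakis[N-phthaloyl-tert-leucinate], has the facial preference that gives (3S) in step 12.

Design note: every oxygen except the two ring A methoxy groups is silylated (aryl TIPS, tertiary TES). The carbene therefore meets no C–H next to oxygen other than OCH3, and one buffered fluoride treatment unmasks all hydroxyls at the end.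

Step 1
Reactants: 1 3,5-dimethoxyphenol
Product: 2 triisopropyl(3,5-dimethoxyphenoxy)silane
Conditions: TIPSCl, imidazole, DMF, 23 °C
Reagents that add atoms: triisopropylsilyl chloride, CC(C)[Si](Cl)(C(C)C)C(C)C
Why: Imidazole-promoted silyl ether formation masks the only acidic proton with a bulky group that directs metalation poorly and resists migration, so the next lithiation is steered by the two methoxy groups alone.

Step 2
Reactants: 2 triisopropyl(3,5-dimethoxyphenoxy)silane
Product: 4 1-[2,6-dimethoxy-4-(triisopropylsilyloxy)phenyl]ethanone, via aryllithium 3 (not isolated)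
Conditions: n-BuLi, THF, 0 → 23 °C; then MeC(O)N(OMe)Me, −78 → 0 °C; aq NH4Cl
Reagents that add atoms: N-methoxy-N-methylacetamide, CC(=O)N(C)OC
Why: Directed ortho-metalation removes the proton flanked by both methoxy groups, and the Weinreb ketone synthesis stops at monoacylation because the chelated tetrahedral adduct persists until work-up.

Step 3
Reactants: 5 geranyl acetate
Product: 8 (2E)-3,7-dimethyloct-2-ene-1,7-diol, via organomercurial 6 (not isolated), via hydroxy acetate 7 (not isolated)
Conditions: Hg(OAc)2, THF–H2O, 23 °C; then 3 M NaOH, NaBH4, 0 °C; then MeOH, 23 °C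
Reagents that add atoms: water, O
Why: Oxymercuration–demercuration hydrates only the remote 6,7-alkene in the Markovnikov sense, because the 2,3-alkene is deactivated by the allylic acetoxy group and keeps its E geometry, and the alkaline borohydride medium then saponifies the acetate.

Step 4
Reactants: 8 (2E)-3,7-dimethyloct-2-ene-1,7-diol
Product: 9 (6E)-8-bromo-2,6-dimethyloct-6-en-2-ol
Conditions: PPh3, CBr4, CH2Cl2, −20 → 0 °C
Reagents that add atoms: carbon tetrabromide, BrC(Br)(Br)Br
Why: In this Appel reaction the alkoxyphosphonium ion forms only at the unhindered primary allylic hydroxyl and is displaced by bromide in SN2 fashion with the E alkene untouched, while the tertiary alcohol is too hindered to be activated at low temperature.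

Step 5
Reactants: 9 (6E)-8-bromo-2,6-dimethyloct-6-en-2-ol
Product: 10 [(6E)-8-bromo-2,6-dimethyloct-6-en-2-yl]oxy(triethyl)silane
Conditions: TESOTf, 2,6-lutidine, CH2Cl2, −78 → 0 °C
Reagents that add atoms: triethylsilyl triflate, CC[Si](CC)(CC)OS(=O)(=O)C(F)(F)F
Why: Silylation with a silyl triflate and a hindered pyridine base is the standard way to cap a tertiary alcohol, and it removes the only proton that would quench the aryllithium of step 7.

Step 6
Reactants: 11 4-bromoresorcinol
Product: 12 1-bromo-2,4-bis(methoxymethoxy)benzene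
Conditions: MOMCl, i-Pr2NEt, CH2Cl2, 0 → 23 °C
Reagents that add atoms: chloromethyl methyl ether, COCCl
Why: O-Alkylation of both phenols (Williamson-type ether formation) installs two acetal ethers that are strong directing groups for the metalation that follows.

Step 7
Reactants: 12 1-bromo-2,4-bis(methoxymethoxy)benzene; 10 [(6E)-8-bromo-2,6-dimethyloct-6-en-2-yl]oxy(triethyl)silane
Product: 14 1-bromo-2,4-bis(methoxymethoxy)-3-[(2E)-3,7-dimethyl-7-(triethylsilyloxy)oct-2-en-1-yl]benzene, via aryllithium 13 (not isolated)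
Conditions: LiTMP (lithium 2,2,6,6-tetramethylpiperidide, from TMPH and n-BuLi), THF, −78 °C; then CuBr·SMe2 (10 mol%), 10, −78 → 0 °C
Reagents that add atoms: none
Why: Directed ortho-metalation with a non-nucleophilic amide removes the proton flanked by both MOM ethers without bromine–lithium exchange (lithium ends meta to bromine, so no aryne can form), and copper-catalysed SN2 allylic substitution of the primary bromide then attaches the chain with its E geometry intact.

Step 8
Reactants: 14 1-bromo-2,4-bis(methoxymethoxy)-3-[(2E)-3,7-dimethyl-7-(triethylsilyloxy)oct-2-en-1-yl]benzene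
Product: 15 4-bromo-2-[(2E)-7-hydroxy-3,7-dimethyloct-2-en-1-yl]benzene-1,3-diol
Conditions: HCl (0.5 M in MeOH), 23–30 °C
Reagents that add atoms: none
Why: Acid-catalysed acetal methanolysis removes both MOM groups and the temporary TES group in one operation, the dilute acid being too weak at this temperature to cyclise the ortho-allyl phenol to a chroman or to ionise the tertiary alcohol.

Step 9
Reactants: 15 4-bromo-2-[(2E)-7-hydroxy-3,7-dimethyloct-2-en-1-yl]benzene-1,3-diol
Product: 17 1-bromo-2,4-bis(triisopropylsilyloxy)-3-[(2E)-3,7-dimethyl-7-(triethylsilyloxy)oct-2-en-1-yl]benzene, via bis-TIPS ether 16 (not isolated)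
Conditions: TIPSOTf (2.3 equiv), 2,6-lutidine, CH2Cl2, 0 °C; then TESOTf (1.3 equiv), −40 → 0 °C
Reagents that add atoms: triisopropylsilyl triflate, CC(C)[Si](OS(=O)(=O)C(F)(F)F)(C(C)C)C(C)C; triethylsilyl triflate, CC[Si](CC)(CC)OS(=O)(=O)C(F)(F)F
Why: In this silyl triflate silylation the two phenols take up the bulky TIPS group, which barely reacts with the tertiary alcohol, and the smaller TESOTf then caps that alcohol, so that no oxygen on this fragment bears a C–H on its substituent.

Step 10
Reactants: 4 1-[2,6-dimethoxy-4-(triisopropylsilyloxy)phenyl]ethanone; 17 1-bromo-2,4-bis(triisopropylsilyloxy)-3-[(2E)-3,7-dimethyl-7-(triethylsilyloxy)oct-2-en-1-yl]benzene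
Product: 18 1-[2,6-dimethoxy-4-(triisopropylsilyloxy)phenyl]-2-{3-[(2E)-3,7-dimethyl-7-(triethylsilyloxy)oct-2-en-1-yl]-2,4-bis(triisopropylsilyloxy)phenyl}ethanone
Conditions: Pd2(dba)3 (2.5 mol%), XPhos (6 mol%), K3PO4, toluene, 85 °C
Reagents that add atoms: none
Why: In this Buchwald–Hartwig-type α-arylation of a ketone, oxidative addition of the aryl bromide to zerovalent palladium, exchange with the potassium enolate of 4 and reductive elimination form the C3–C1' bond, and the reaction stops at monoarylation because the more acidic product rests as a hindered enolate.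

Step 11
Reactants: 18 the deoxybenzoin of step 10
Product: 19 2-diazo-1-[2,6-dimethoxy-4-(triisopropylsilyloxy)phenyl]-2-{3-[(2E)-3,7-dimethyl-7-(triethylsilyloxy)oct-2-en-1-yl]-2,4-bis(triisopropylsilyloxy)phenyl}ethanone
Conditions: p-ABSA, DBU, MeCN, 0 → 23 °C
Reagents that add atoms: 4-acetamidobenzenesulfonyl azide, CC(=O)Nc1ccc(cc1)S(=O)(=O)N=[N+]=[N-]
Why: In this Regitz diazo transfer the DBU-generated enolate of the doubly activated benzylic methylene attacks the terminal nitrogen of the sulfonyl azide and the adduct collapses to the diazo ketone and the sulfonamide, under conditions that leave aryl silyl ethers intact.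

Step 12
Reactants: 19 the α-diazo deoxybenzoin of step 11
Product: 20 (3S)-5-methoxy-7-(triisopropylsilyloxy)-3-{3-[(2E)-3,7-dimethyl-7-(triethylsilyloxy)oct-2-en-1-yl]-2,4-bis(triisopropylsilyloxy)phenyl}chroman-4-one
Conditions: Rh2(PTTL)4 (1 mol%, the enantiomer that furnishes the 3S ketone), toluene, −20 → 0 °C, slow addition of 19 (final 0.01 M)
Reagents that add atoms: none
Why: Proposed new method: Loss of N2 from 19 at the dirhodium core gives a carbene at C3 with ring B as donor and the aroyl group as acceptor, and this carbene inserts into a C–H bond of an ortho OCH3 group in a concerted, asynchronous three-centre event in which the hydrogen moves to C3 while C2–C3 forms. The closest known reaction types are dirhodium-catalysed intramolecular C–H insertions of ortho-alkoxyaryl diazo ketones that give chroman-4-ones, enantioselective cyclisations of α-aryl-α-diazo ketones with this catalyst family, and insertions of aryl-substituted carbenes into methyl ether C–H bonds. Ring C closes by 1,6-insertion (carbene carbon C3 counted as atom 1, the methoxy carbon as atom 6) through a six-membered arrangement, the 1,5-position being the ether oxygen, which offers no C–H. The new stereocentre C3 is controlled by the chiral N-phthaloyl-tert-leucinate ligand wall, which decides the face of the carbene plane that the C–H bond approaches, and because C–C and C–H bonds form together without an enol intermediate that choice should pass into the ketone. The step needs insertion to win over oxonium ylide formation, carbene dimerisation and attack on the side chain; the substrate secures this through its twisted 2,6-dimethoxyaryl ketone, which holds an oxygen-activated CH3 over the carbene in either rotamer, through silyl ethers with no C–H next to oxygen, and through an alkene placed meta to the carbene-bearing carbon and out of reach, while slow addition at high dilution suppresses bimolecular paths.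

Step 13
Reactants: 20 the (3S)-5-O-methyl isoflavanone of step 12
Product: 21 (3S)-5-hydroxy-7-(triisopropylsilyloxy)-3-{3-[(2E)-3,7-dimethyl-7-(triethylsilyloxy)oct-2-en-1-yl]-2,4-bis(triisopropylsilyloxy)phenyl}chroman-4-one
Conditions: MgI2·OEt2 (3 equiv), toluene–Et2O, 50 °C; aq NH4Cl
Reagents that add atoms: none
Why: In this chelation-controlled ether cleavage magnesium binds the C4 carbonyl and the peri C5 methoxy oxygen and iodide removes the methyl group by SN2 attack, while the unchelated silyl ethers and the alkene are left alone and the absence of base keeps C3 from enolising.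

Step 14
Reactants: 21 the (3S)-5-hydroxy silyl-protected isoflavanone of step 13
Product: 22 (3S)-5,7-dihydroxy-3-{2,4-dihydroxy-3-[(2E)-7-hydroxy-3,7-dimethyloct-2-en-1-yl]phenyl}chroman-4-one (target)
Conditions: HF·pyridine, pyridine, THF, 0 → 23 °C
Reagents that add atoms: none
Why: Fluoride-mediated desilylation, driven by Si–F bond formation, removes the three aryl TIPS ethers and the tertiary TES ether, and the pyridine-buffered, weakly acidic medium should neither enolise C3 nor cyclise the ortho-allyl phenol.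

Compound list

1 | 3,5-dimethoxyphenol | COc1cc(O)cc(OC)c1 | starting material
2 | triisopropyl(3,5-dimethoxyphenoxy)silane | COc1cc(O[Si](C(C)C)(C(C)C)C(C)C)cc(OC)c1 | intermediate
3 | [2,6-dimethoxy-4-(triisopropylsilyloxy)phenyl]lithium (not isolated) | [Li]c1c(OC)cc(O[Si](C(C)C)(C(C)C)C(C)C)cc1OC | intermediate
4 | 1-[2,6-dimethoxy-4-(triisopropylsilyloxy)phenyl]ethanone | CC(=O)c1c(OC)cc(O[Si](C(C)C)(C(C)C)C(C)C)cc1OC | intermediate
5 | geranyl acetate, (2E)-3,7-dimethylocta-2,6-dien-1-yl acetate | CC(C)=CCC/C(C)=C/COC(C)=O | starting material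
6 | (2E)-6-(acetoxymercurio)-7-hydroxy-3,7-dimethyloct-2-en-1-yl acetate, racemic at C6 (not isolated) | CC(C)(O)C([Hg]OC(C)=O)CC/C(C)=C/COC(C)=O | intermediate
7 | (2E)-7-hydroxy-3,7-dimethyloct-2-en-1-yl acetate (not isolated) | CC(C)(O)CCC/C(C)=C/COC(C)=O | intermediate
8 | (2E)-3,7-dimethyloct-2-ene-1,7-diol | CC(C)(O)CCC/C(C)=C/CO | intermediate
9 | (6E)-8-bromo-2,6-dimethyloct-6-en-2-ol | CC(C)(O)CCC/C(C)=C/CBr | intermediate
10 | [(6E)-8-bromo-2,6-dimethyloct-6-en-2-yl]oxy(triethyl)silane | CC[Si](CC)(CC)OC(C)(C)CCC/C(C)=C/CBr | intermediate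
11 | 4-bromoresorcinol, 4-bromobenzene-1,3-diol | Oc1ccc(Br)c(O)c1 | starting material
12 | 1-bromo-2,4-bis(methoxymethoxy)benzene | COCOc1ccc(Br)c(OCOC)c1 | intermediate
13 | [3-bromo-2,6-bis(methoxymethoxy)phenyl]lithium (not isolated) | COCOc1ccc(Br)c(OCOC)c1[Li] | intermediate
14 | 1-bromo-2,4-bis(methoxymethoxy)-3-[(2E)-3,7-dimethyl-7-(triethylsilyloxy)oct-2-en-1-yl]benzene | C/C(=C\Cc1c(OCOC)ccc(Br)c1OCOC)CCCC(C)(C)O[Si](CC)(CC)CC | intermediate
15 | 4-bromo-2-[(2E)-7-hydroxy-3,7-dimethyloct-2-en-1-yl]benzene-1,3-diol | C/C(=C\Cc1c(O)ccc(Br)c1O)CCCC(C)(C)O | intermediate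
16 | (6E)-8-[3-bromo-2,6-bis(triisopropylsilyloxy)phenyl]-2,6-dimethyloct-6-en-2-ol (not isolated) | C/C(=C\Cc1c(O[Si](C(C)C)(C(C)C)C(C)C)ccc(Br)c1O[Si](C(C)C)(C(C)C)C(C)C)CCCC(C)(C)O | intermediate
17 | 1-bromo-2,4-bis(triisopropylsilyloxy)-3-[(2E)-3,7-dimethyl-7-(triethylsilyloxy)oct-2-en-1-yl]benzene | C/C(=C\Cc1c(O[Si](C(C)C)(C(C)C)C(C)C)ccc(Br)c1O[Si](C(C)C)(C(C)C)C(C)C)CCCC(C)(C)O[Si](CC)(CC)CC | intermediate
18 | 1-[2,6-dimethoxy-4-(triisopropylsilyloxy)phenyl]-2-{3-[(2E)-3,7-dimethyl-7-(triethylsilyloxy)oct-2-en-1-yl]-2,4-bis(triisopropylsilyloxy)phenyl}ethanone (deoxybenzoin) | C/C(=C\Cc1c(O[Si](C(C)C)(C(C)C)C(C)C)ccc(CC(=O)c2c(OC)cc(O[Si](C(C)C)(C(C)C)C(C)C)cc2OC)c1O[Si](C(C)C)(C(C)C)C(C)C)CCCC(C)(C)O[Si](CC)(CC)CC | intermediate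
19 | 2-diazo-1-[2,6-dimethoxy-4-(triisopropylsilyloxy)phenyl]-2-{3-[(2E)-3,7-dimethyl-7-(triethylsilyloxy)oct-2-en-1-yl]-2,4-bis(triisopropylsilyloxy)phenyl}ethanone (α-diazo deoxybenzoin) | C/C(=C\Cc1c(O[Si](C(C)C)(C(C)C)C(C)C)ccc(C(=[N+]=[N-])C(=O)c2c(OC)cc(O[Si](C(C)C)(C(C)C)C(C)C)cc2OC)c1O[Si](C(C)C)(C(C)C)C(C)C)CCCC(C)(C)O[Si](CC)(CC)CC | intermediate
20 | (3S)-5-methoxy-7-(triisopropylsilyloxy)-3-{3-[(2E)-3,7-dimethyl-7-(triethylsilyloxy)oct-2-en-1-yl]-2,4-bis(triisopropylsilyloxy)phenyl}chroman-4-one | C/C(=C\Cc1c(O[Si](C(C)C)(C(C)C)C(C)C)ccc([C@H]2COc3cc(O[Si](C(C)C)(C(C)C)C(C)C)cc(OC)c3C2=O)c1O[Si](C(C)C)(C(C)C)C(C)C)CCCC(C)(C)O[Si](CC)(CC)CC | intermediate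
21 | (3S)-5-hydroxy-7-(triisopropylsilyloxy)-3-{3-[(2E)-3,7-dimethyl-7-(triethylsilyloxy)oct-2-en-1-yl]-2,4-bis(triisopropylsilyloxy)phenyl}chroman-4-one | C/C(=C\Cc1c(O[Si](C(C)C)(C(C)C)C(C)C)ccc([C@H]2COc3cc(O[Si](C(C)C)(C(C)C)C(C)C)cc(O)c3C2=O)c1O[Si](C(C)C)(C(C)C)C(C)C)CCCC(C)(C)O[Si](CC)(CC)CC | intermediate
22 | (3S)-5,7-dihydroxy-3-{2,4-dihydroxy-3-[(2E)-7-hydroxy-3,7-dimethyloct-2-en-1-yl]phenyl}chroman-4-one | C/C(=C\Cc1c(O)ccc([C@H]2COc3cc(O)cc(O)c3C2=O)c1O)CCCC(C)(C)O | target

Total step count: 14.
Longest linear sequence: 11 steps (steps 3, 4, 5, 7, 8, 9, 10, 11, 12, 13, 14, from geranyl acetate).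

Steps most likely to fail

Step 12 (the proposed insertion). The carbene may be captured by the methoxy oxygen instead of the C–H bond, giving an oxonium ylide that rearranges to a benzofuranone. It may also dimerise, or insert with poor facial selectivity. The fallback uses known chemistry only; it sets out from deoxybenzoin 18 and comes back to the route at 20. Chelation-controlled mono-demethylation of 18 with MgI2·OEt2 should give the ortho-hydroxy deoxybenzoin F1. Heating with N,N-dimethylformamide dimethyl acetal in toluene should then close ring C through the enaminone to the isoflavone F2. Asymmetric transfer hydrogenation with RuCl(p-cymene)[(S,S)-TsDPEN] and HCO2H–Et3N should reduce the C2–C3 double bond and then the ketone, with dynamic kinetic resolution of the labile C3 centre, to the cis-(3S,4S)-isoflavan-4-ol F3. That sense is expected by analogy with simple aryl ketones, and the mirror-image ligand is the alternative. Oxidation of the carbinol with Dess–Martin periodinane buffered by NaHCO3 should then restore the C4 ketone without touching C3 and deliver 20.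

Step 10 (α-arylation). Oxidative addition to the electron-rich bromide flanked by a bulky silyloxy group may be slow, and the hot basic medium may cause silyl loss or migration next to the product enolate. The fallback forms the C4–ring A bond by acylation under cold conditions; it sets out from bromide 17 and comes back at 18. Negishi coupling of 17 with the Reformatsky reagent BrZnCH2CO2Et (Pd2(dba)3, XPhos, THF, 23–50 °C, no base) should give the ethyl arylacetate F4. Treatment with MeNH(OMe)·HCl and i-PrMgCl at −20 °C should convert it into the Weinreb amide F5. Addition of aryllithium 3 (made from 2 as in step 2) at −78 °C should then give 18.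

Step 13 (demethylation after the stereocentre is set). The magnesium chelate may promote enolisation at C3 and erode the enantiomeric purity, or silyl groups may be lost with cyclisation of the freed phenol onto the alkene. The fallback moves the demethylation ahead of the stereogenic step; it sets out from 18 and comes back at the target 22. Compound 18 is demethylated to the ortho-hydroxy deoxybenzoin F1 as in the first fallback. Silylation with TIPSOTf and 2,6-lutidine should give the tetrasilyl deoxybenzoin F6, and diazo transfer as in step 11 the diazo ketone F7. The insertion of step 12 into the one remaining methoxy group should give the (3S)-5,7-bis(triisopropylsilyloxy) isoflavanone F8, with the bulky silyloxy group expected to turn away from the catalyst. Buffered HF·pyridine as in step 14 should then give 22 directly.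

Further compounds

F1 | step 12 | 1-[2-hydroxy-6-methoxy-4-(triisopropylsilyloxy)phenyl]-2-{3-[(2E)-3,7-dimethyl-7-(triethylsilyloxy)oct-2-en-1-yl]-2,4-bis(triisopropylsilyloxy)phenyl}ethanone | C/C(=C\Cc1c(O[Si](C(C)C)(C(C)C)C(C)C)ccc(CC(=O)c2c(O)cc(O[Si](C(C)C)(C(C)C)C(C)C)cc2OC)c1O[Si](C(C)C)(C(C)C)C(C)C)CCCC(C)(C)O[Si](CC)(CC)CC
F2 | step 12 | 5-methoxy-7-(triisopropylsilyloxy)-3-{3-[(2E)-3,7-dimethyl-7-(triethylsilyloxy)oct-2-en-1-yl]-2,4-bis(triisopropylsilyloxy)phenyl}chromen-4-one (isoflavone) | C/C(=C\Cc1c(O[Si](C(C)C)(C(C)C)C(C)C)ccc(C2=COc3cc(O[Si](C(C)C)(C(C)C)C(C)C)cc(OC)c3C2=O)c1O[Si](C(C)C)(C(C)C)C(C)C)CCCC(C)(C)O[Si](CC)(CC)CC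
F3 | step 12 | (3S,4S)-cis-5-methoxy-7-(triisopropylsilyloxy)-3-{3-[(2E)-3,7-dimethyl-7-(triethylsilyloxy)oct-2-en-1-yl]-2,4-bis(triisopropylsilyloxy)phenyl}chroman-4-ol | C/C(=C\Cc1c(O[Si](C(C)C)(C(C)C)C(C)C)ccc([C@H]2COc3cc(O[Si](C(C)C)(C(C)C)C(C)C)cc(OC)c3[C@H]2O)c1O[Si](C(C)C)(C(C)C)C(C)C)CCCC(C)(C)O[Si](CC)(CC)CC
F4 | step 10 | ethyl 2-{3-[(2E)-3,7-dimethyl-7-(triethylsilyloxy)oct-2-en-1-yl]-2,4-bis(triisopropylsilyloxy)phenyl}acetate | C/C(=C\Cc1c(O[Si](C(C)C)(C(C)C)C(C)C)ccc(CC(=O)OCC)c1O[Si](C(C)C)(C(C)C)C(C)C)CCCC(C)(C)O[Si](CC)(CC)CC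
F5 | step 10 | N-methoxy-N-methyl-2-{3-[(2E)-3,7-dimethyl-7-(triethylsilyloxy)oct-2-en-1-yl]-2,4-bis(triisopropylsilyloxy)phenyl}acetamide | C/C(=C\Cc1c(O[Si](C(C)C)(C(C)C)C(C)C)ccc(CC(=O)N(C)OC)c1O[Si](C(C)C)(C(C)C)C(C)C)CCCC(C)(C)O[Si](CC)(CC)CC
F6 | step 13 | 1-[2-methoxy-4,6-bis(triisopropylsilyloxy)phenyl]-2-{3-[(2E)-3,7-dimethyl-7-(triethylsilyloxy)oct-2-en-1-yl]-2,4-bis(triisopropylsilyloxy)phenyl}ethanone | C/C(=C\Cc1c(O[Si](C(C)C)(C(C)C)C(C)C)ccc(CC(=O)c2c(O[Si](C(C)C)(C(C)C)C(C)C)cc(O[Si](C(C)C)(C(C)C)C(C)C)cc2OC)c1O[Si](C(C)C)(C(C)C)C(C)C)CCCC(C)(C)O[Si](CC)(CC)CC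
F7 | step 13 | 2-diazo-1-[2-methoxy-4,6-bis(triisopropylsilyloxy)phenyl]-2-{3-[(2E)-3,7-dimethyl-7-(triethylsilyloxy)oct-2-en-1-yl]-2,4-bis(triisopropylsilyloxy)phenyl}ethanone | C/C(=C\Cc1c(O[Si](C(C)C)(C(C)C)C(C)C)ccc(C(=[N+]=[N-])C(=O)c2c(O[Si](C(C)C)(C(C)C)C(C)C)cc(O[Si](C(C)C)(C(C)C)C(C)C)cc2OC)c1O[Si](C(C)C)(C(C)C)C(C)C)CCCC(C)(C)O[Si](CC)(CC)CC
F8 | step 13 | (3S)-5,7-bis(triisopropylsilyloxy)-3-{3-[(2E)-3,7-dimethyl-7-(triethylsilyloxy)oct-2-en-1-yl]-2,4-bis(triisopropylsilyloxy)phenyl}chroman-4-one | C/C(=C\Cc1c(O[Si](C(C)C)(C(C)C)C(C)C)ccc([C@H]2COc3cc(O[Si](C(C)C)(C(C)C)C(C)C)cc(O[Si](C(C)C)(C(C)C)C(C)C)c3C2=O)c1O[Si](C(C)C)(C(C)C)C(C)C)CCCC(C)(C)O[Si](CC)(CC)CC
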